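## The problem

Compound 25 is a depside: two benzene rings joined only by an aryl ester between the C1 carbonyl of ring A and O-4' of ring B. It has no stereocentre, so the task is to place substituents correctly around two crowded arenes and then to join them. Ring B (C1' CO2H, C2' OH, C3' CH3, C4' O-acyl, C6' CH3) is the β-orsellinic acid pattern and can be bought as its methyl ester 19. Ring A is the hard half: C1 carbonyl, C2 OMe, C3 CH2OH, C4 OMe and C6 CH3 leave only C5 with hydrogen, and four different groups stand side by side from C1 to C4. Electrophilic substitution of an orsellinate writes this pattern poorly, because C3 competes with C5 and the two oxygens with each other. The ester links a di-ortho-substituted benzoic acid to a phenol next to a methyl group, so its formation is slow and must choose O-4' over O-2'. Three groups limit the conditions: the aryl ester (hydroxide, alkoxide), the salicylic acid of ring B (decarboxylation when heated in acid), and the C3 hydroxymethyl group, which lies between two methoxy groups and so ionises in acid and is open to hydrogenolysis. The feature that opens the key step is that ring A is a resorcinol diether with its carbon substituent at C3 between the two oxygens and an ester–methyl pair at C1 and C6. The unit C4–C1–C6–C5 with its ester and methyl group is the skeleton of a vinylketene and C3–C2 with CH2O and OMe is an alkoxyalkyne, so a vinylketene–ynol ether benzannulation assigns every position of ring A through the two reactants.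

## Retrosynthesis

**Unmasking (25 from 24 from 23).** The last cuts are the O–Si bond on the C3 hydroxymethyl oxygen and, before it, the benzyl–oxygen bond of the ring B ester. A silyl ether is preferred on the benzylic oxygen because an acyl group there would itself be hydrogenolysed and would have to leave under conditions that threaten the aryl ester. A benzyl ester is preferred on ring B because it leaves without hydroxide. The benzyl group goes first, so that the benzylic oxygen still carries silicon during hydrogenolysis and the final step is a near-neutral desilylation. Precursor 23 differs from the target only in two protecting groups; the forward steps must leave the aryl ester alone.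

**Depside ester (23 from 18 and 21).** The bond between the ring A carbonyl carbon and O-4' is cut. It is the only bond between the rings and divides the molecule into two arenes of similar size. The neighbouring choice, building a ring onto a finished aryl ester, would carry that ester through ring-forming chemistry. Acid 18 is activated as aroyl chloride 22. Phenol 21 comes from commercial ester 19 through acid 20. The forward step must activate a di-ortho-substituted acid without acid, because of the silyl ether, and must acylate O-4' in preference to the hydrogen-bonded O-2'.

**Ester release and O-methylation (18 from 17 from 16).** The benzyl–oxygen bond of the ring A ester and the O–CH3 bond at C4 are cut. The ring A carboxyl is carried as a benzyl ester because a 2,6-disubstituted benzoate cannot be saponified under tolerable conditions, whereas hydrogenolysis attacks the benzyl carbon. The C4 methyl group is added late because the ring-forming step delivers C4 as the one free phenol of ring A. Both forward steps are routine.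

**Ring A (16 from 5 and 11).** Three ring bonds are cut: C3–C4, C1–C2 and C4–C5. Cutting substituents off a preformed arene instead would return to the regiochemical problem of the orsellinate series; other ring cuts are weighed below. The precursors are acyclic: acid chloride 5 holds C4, C1, C6 and C5 with the ester and the methyl group, and ynol ether 11 holds C3 and C2 with CH2O and OMe. In the forward sense a tertiary amine generates vinylketene 12 from 5, 11 adds to give cyclobutenone 13, and heating opens 13 to dienylketene 14, which closes to cyclohexadienone 15 and tautomerises to 16. The step must make the ketene react at its C=C bond and not through the ester carbonyl, and the ring opening must turn the isopropenyl group toward the ketene.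

**Acid chloride (5 from 4 from 3 from 1 and 2).** The C–Cl bond, the tert-butyl ester and the C=C bond that becomes C1–C6 are cut. Mixed malonate 1 is chosen over a symmetrical diester so that the ester to be removed is marked from the start and no statistical hydrolysis is needed. Both 1 and 2 are commercial. The forward steps are a Knoevenagel condensation with a ketone, an acidolysis and a chloride formation.

**Ynol ether (11 from 10 from 6 and 7).** The O–Si bond and the C–C bond between the alkyne and the CH2O carbon are cut. Acetal 6 is a cheap source of the methoxyethynyl anion 8, which formaldehyde 7 traps as alkoxide 9. An alkoxyalkyne is not easily made by putting oxygen on an existing alkyne, so the alkyne is built with its oxygen in place. The forward steps must handle the small, acid-labile alcohol 10 under neutral conditions until it is silylated.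

## Roads not taken

**Alternative 1:** The cut removes two neighbouring substituents from a finished ring A, the C3–CHO and C4–O bonds. In the forward direction fluoride turns the ortho-silylaryl triflate A1 into aryne A2 (triple bond C3–C4). N,N-Dimethylformamide A3 adds across it with oxygen at C4 and the formyl carbon at C3, and water releases the ortho-hydroxy aldehyde A4.
- Merits: the reaction type is established for arynes. The C2 methoxy group should steer the oxygen nucleophile to the remote aryne carbon C4, which is the required sense. The C3 carbon and the C4 oxygen arrive together.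
- Weak points: no ring is formed. A1 is already a pentasubstituted benzene, so most of the substitution problem of ring A must be solved by other means before the key step. A4 still needs methylation, reduction, protection and cleavage of a di-ortho-substituted methyl ester that resists saponification.
- Comparison: in reliability of the key reaction this road is better than the chosen plan, whose key step is untested. The chosen plan sets against that the assembly of ring A from two acyclic pieces in one operation with every substituent assigned, a benzyl ester that leaves by hydrogenolysis, and a fallback of known chemistry from 11.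

**Alternative 2:** The cut opens ring A at C2–C3 and C1–C6. In the forward direction pyrone A5 and the donor–acceptor alkyne A6 combine in a thermal Diels–Alder reaction, pyrone C3 bonding to the methoxy-bearing alkyne carbon and pyrone C6 to the ester-bearing one. Extrusion of the lactone bridge then gives arene A7, which is the same compound as 17.
- Merits: both methoxy groups are delivered, so no phenol has to be methylated and the road enters the chosen route one step beyond 16. The polarities of diene and alkyne match. Aromatisation is irreversible, and no ester carbonyl competes as a reaction site. In regiochemical certainty and in steps after ring formation this road is as good as or better than the chosen one.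
- Weak points: 4-methoxypyranones are sluggish dienes and A6 is a deactivated, heat-sensitive dienophile, so high temperatures are expected, at which the silyl ether and A6 are at risk. A5 requires hydroxymethylation at C3 of a 4-methoxypyranone, where formaldehyde tends to bridge two pyrone units.
- Comparison: the chosen plan sets against it that its bond-forming event joins a strongly electrophilic ketene to a strongly nucleophilic alkyne at or below room temperature, with heat needed only for unimolecular electrocyclic steps. Its partners come in three and two steps from bulk chemicals, and a lapse of periselectivity within the carbocyclic manifold is repaired by the methylation of step 7.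

**Alternative 3:** The cut is made in ring B, at the C1'–C6' bond. In the forward direction mild aqueous base near 0 °C induces intramolecular aldol addition of the C2 carbanion of triketo ester A8 to its C7 carbonyl; loss of water and aromatisation give the benzyl ester A9, which is the same compound as 21.
- Merits: the closure follows the biosynthetic logic and delivers the benzyl ester directly. It spares the hydrolysis of 19 and the handling of the decarboxylation-prone acid 20, and in that respect is better than steps 9 and 10.
- Weak points: A8 is a sensitive polycarbonyl compound that needs polyanion acylation chemistry and correct placement of its C4 methyl group. Aldol, Claisen and pyranone closures compete. The ring-forming effort is spent on the ring that can be bought, and ring A is left unsolved.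
- Comparison: the chosen plan sets two ordinary steps from commercial 19 against the cleaner entry to 21, and keeps its ring construction for ring A.

Key step: step 6

Remark on the chemistry: 25 has no stereocentre; the only stereocentre on the route is the quaternary carbon of transient 13, which forms racemic and is lost on ring opening. Paraformaldehyde 7 is written as its monomer.

## Route

Step 1
Reactants: 1 benzyl tert-butyl malonate; 2 acetone
Product: 3 1-benzyl 3-tert-butyl 2-(propan-2-ylidene)propanedioate
Conditions: TiCl4, pyridine, THF, 0 °C → rt
Reagents that add atoms: none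
Why: TiCl4/pyridine-mediated Knoevenagel condensation is the standard way to condense a malonate with a simple ketone; pyridine and THF buffer the Lewis acid, so the tert-butyl and benzyl esters should stay intact.

Step 2
Reactants: 3 1-benzyl 3-tert-butyl 2-(propan-2-ylidene)propanedioate
Product: 4 2-[(benzyloxy)carbonyl]-3-methylbut-2-enoic acid
Conditions: TFA, CH2Cl2, 0 °C → rt
Reagents that add atoms: none
Why: Acidolysis of a tert-butyl ester (loss of the tert-butyl cation as isobutene) is orthogonal to the benzyl ester and gives the half ester without statistical hydrolysis; should acid move the double bond into the β,γ-position, that isomer would give the same ketene 12 in step 6.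

Step 3
Reactants: 4 2-[(benzyloxy)carbonyl]-3-methylbut-2-enoic acid
Product: 5 benzyl 2-(chlorocarbonyl)-3-methylbut-2-enoate
Conditions: (COCl)2, DMF (cat.), CH2Cl2, 0 °C → rt; used crude
Reagents that add atoms: oxalyl chloride, O=C(Cl)C(=O)Cl
Why: Oxalyl chloride with catalytic DMF (Vilsmeier-type activation) converts a carboxylic acid into its chloride at room temperature; 5 has no α-hydrogen and should be stable until base is added.

Step 4
Reactants: 6 2-chloro-1,1-dimethoxyethane; 7 paraformaldehyde
Product: 10 3-methoxyprop-2-yn-1-ol, via (methoxyethynyl)lithium 8 (not isolated), via lithium 3-methoxyprop-2-yn-1-olate 9 (not isolated)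
Conditions: LiNEt2 (3 equiv, from n-BuLi and Et2NH), THF, 0 °C; then 7, −78 °C → rt; H2O (pH 7)
Reagents that add atoms: none
Why: Three equivalents of lithium amide carry the chloroacetal through loss of methanol, loss of HCl and deprotonation, the standard route to an alkoxyethynyllithium, which adds to formaldehyde like any lithium acetylide; a neutral work-up protects the hydroxy ynol ether from acid-catalysed Meyer–Schuster rearrangement.

Step 5
Reactants: 10 3-methoxyprop-2-yn-1-ol
Product: 11 tert-butyl[(3-methoxyprop-2-yn-1-yl)oxy]dimethylsilane
Conditions: TBSCl, imidazole, CH2Cl2, 0 °C → rt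
Reagents that add atoms: tert-butyldimethylsilyl chloride, CC(C)(C)[Si](C)(C)Cl
Why: Silylation of a primary alcohol with TBSCl and imidazole is routine and runs under basic conditions that the acid-labile ynol ether tolerates; the silyl ether makes the alkyne non-volatile and hides the hydroxyl from the ketene.

Step 6
Reactants: 5 benzyl 2-(chlorocarbonyl)-3-methylbut-2-enoate; 11 tert-butyl[(3-methoxyprop-2-yn-1-yl)oxy]dimethylsilane
Product: 16 benzyl 3-({[tert-butyl(dimethyl)silyl]oxy}methyl)-4-hydroxy-2-methoxy-6-methylbenzoate, via vinylketene 12 (not isolated), via vinylcyclobutenone 13 (not isolated), via dienylketene 14 (not isolated), via cyclohexadienone 15 (not isolated)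
Conditions: 5 added slowly to 11 (1.5 equiv) and Et3N, toluene, 0 °C → rt; then 90 °C
Reagents that add atoms: none
Why: Proposed new method: Et3N removes a γ-hydrogen of 5 and chloride leaves (1,4-dehydrochlorination) to give the ester-substituted vinylketene 12, which the electron-rich ynol ether 11 traps by (2+2) cycloaddition, its carbon remote from oxygen bonding to the ketene carbonyl carbon (C3–C4) and its methoxy-bearing carbon to the ketene α-carbon (C1–C2), giving 4-vinylcyclobutenone 13. On heating, 13 undergoes conrotatory 4π ring opening to dienylketene 14, ring A is closed by disrotatory 6π electrocyclisation (C4–C5) to cyclohexadienone 15, and 15 tautomerises to phenol 16, the four-membered ring being only a transient. The closest known reaction type is the Danheiser benzannulation, in which the vinylketene comes from a cyclobutenone or from Wolff rearrangement of an unsaturated diazo ketone and carries no ester on the ketene carbon; trapping of simple ketenes, made from acid chlorides and Et3N, by alkoxyalkynes is also known. No stereocentre survives, since the quaternary carbon of 13 forms racemic and becomes sp2 on ring opening. The regiochemistry of the (2+2) step follows from the polarisation of the ynol ether toward the ketene carbonyl carbon, which the ester makes still more electrophilic. The opening of 13 must place the isopropenyl group and not the ester cis to the ketene; because the opening is reversible and only rotamer 14 is drained by the irreversible 6π closure, the unproductive isomer can return through 13. The periselectivity needed is carbon–carbon (2+2) addition and not (4+2) addition across the ketene and the ester carbonyl, which the weak nucleophilicity of an ester oxygen, a non-polar solvent and slow generation of 12 in excess 11 should favour; a direct (4+2) addition across the vinylketene diene would only exchange the hydroxyl and methoxy positions (C2 and C4) and is levelled by step 7.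

Step 7
Reactants: 16 benzyl 3-({[tert-butyl(dimethyl)silyl]oxy}methyl)-4-hydroxy-2-methoxy-6-methylbenzoate
Product: 17 benzyl 3-({[tert-butyl(dimethyl)silyl]oxy}methyl)-2,4-dimethoxy-6-methylbenzoate
Conditions: MeI, K2CO3, acetone, 50 °C
Reagents that add atoms: iodomethane, CI
Why: Williamson O-methylation of the phenoxide is standard and leaves the silyl ether and the benzyl ester alone; any C2-hydroxy, C4-methoxy regioisomer from the other cycloaddition mode would be methylated to the same compound 17.

Step 8
Reactants: 17 benzyl 3-({[tert-butyl(dimethyl)silyl]oxy}methyl)-2,4-dimethoxy-6-methylbenzoate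
Product: 18 3-({[tert-butyl(dimethyl)silyl]oxy}methyl)-2,4-dimethoxy-6-methylbenzoic acid
Conditions: H2 (1 atm), 10% Pd/C, EtOAc, rt
Reagents that add atoms: none
Why: Catalytic hydrogenolysis cleaves the benzyl ester at the benzyl–oxygen bond and so frees a di-ortho-substituted acid that would resist saponification; in neutral ethyl acetate the benzylic silyl ether is expected to stay.

Step 9
Reactants: 19 methyl 2,4-dihydroxy-3,6-dimethylbenzoate
Product: 20 2,4-dihydroxy-3,6-dimethylbenzoic acid
Conditions: KOH, H2O/DMSO, 60 °C, N2; then HCl (aq.), 0 °C
Reagents that add atoms: potassium hydroxide, [K+].[OH-]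
Why: Alkaline ester hydrolysis; the carboxylate is stable in base, and acidification in the cold keeps the 2,4-dihydroxybenzoic acid from decarboxylating.

Step 10
Reactants: 20 2,4-dihydroxy-3,6-dimethylbenzoic acid
Product: 21 benzyl 2,4-dihydroxy-3,6-dimethylbenzoate
Conditions: BnBr, KHCO3, DMF, rt
Reagents that add atoms: benzyl bromide, BrCc1ccccc1
Why: KHCO3 deprotonates only the carboxylic acid, so SN2 alkylation with benzyl bromide gives the ester and leaves both phenols free.

Step 11
Reactants: 18 3-({[tert-butyl(dimethyl)silyl]oxy}methyl)-2,4-dimethoxy-6-methylbenzoic acid; 21 benzyl 2,4-dihydroxy-3,6-dimethylbenzoate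
Product: 23 benzyl 4-{[3-({[tert-butyl(dimethyl)silyl]oxy}methyl)-2,4-dimethoxy-6-methylbenzoyl]oxy}-2-hydroxy-3,6-dimethylbenzoate, via aroyl chloride 22 (not isolated)
Conditions: 1-chloro-N,N,2-trimethylprop-1-en-1-amine, CH2Cl2, 0 °C → rt; then 21, Et3N, DMAP, CH2Cl2, rt
Reagents that add atoms: none
Why: The α-chloroenamine turns the acid into aroyl chloride 22 under neutral conditions that spare the silyl ether, and DMAP-catalysed acyl transfer then esterifies the phenol; O-4' reacts because the 2'-hydroxyl is hydrogen-bonded to the ester carbonyl and shielded on both sides, the usual selectivity of β-orsellinates.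

Step 12
Reactants: 23 benzyl 4-{[3-({[tert-butyl(dimethyl)silyl]oxy}methyl)-2,4-dimethoxy-6-methylbenzoyl]oxy}-2-hydroxy-3,6-dimethylbenzoate
Product: 24 4-{[3-({[tert-butyl(dimethyl)silyl]oxy}methyl)-2,4-dimethoxy-6-methylbenzoyl]oxy}-2-hydroxy-3,6-dimethylbenzoic acid
Conditions: H2 (1 atm), 10% Pd/C, EtOAc, rt
Reagents that add atoms: none
Why: Hydrogenolysis of the benzyl ester as in step 8; the aryl ester has no benzylic C–O bond, and the C3 oxygen is still silylated, so no free electron-rich benzylic alcohol meets hydrogen and Pd/C.

Step 13
Reactants: 24 4-{[3-({[tert-butyl(dimethyl)silyl]oxy}methyl)-2,4-dimethoxy-6-methylbenzoyl]oxy}-2-hydroxy-3,6-dimethylbenzoic acid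
Product: 25 2-hydroxy-4-{[3-(hydroxymethyl)-2,4-dimethoxy-6-methylbenzoyl]oxy}-3,6-dimethylbenzoic acid
Conditions: HF·pyridine, pyridine, THF, 0 °C → rt
Reagents that add atoms: none
Why: Fluoride-induced desilylation with pyridine-buffered HF·pyridine is close to neutral, so the aryl ester, the salicylic acid and the acid-sensitive benzylic alcohol should all survive.

## Compound list

1 | benzyl tert-butyl malonate (1-benzyl 3-tert-butyl propanedioate) | O=C(CC(=O)OC(C)(C)C)OCc1ccccc1 | starting material
2 | acetone | CC(C)=O | starting material
3 | 1-benzyl 3-tert-butyl 2-(propan-2-ylidene)propanedioate | CC(C)=C(C(=O)OCc1ccccc1)C(=O)OC(C)(C)C | intermediate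
4 | 2-[(benzyloxy)carbonyl]-3-methylbut-2-enoic acid | CC(C)=C(C(=O)O)C(=O)OCc1ccccc1 | intermediate
5 | benzyl 2-(chlorocarbonyl)-3-methylbut-2-enoate | CC(C)=C(C(Cl)=O)C(=O)OCc1ccccc1 | intermediate
6 | 2-chloro-1,1-dimethoxyethane (chloroacetaldehyde dimethyl acetal) | COC(CCl)OC | starting material
7 | paraformaldehyde (as formaldehyde) | C=O | starting material
8 | (methoxyethynyl)lithium | COC#C[Li] | intermediate
9 | lithium 3-methoxyprop-2-yn-1-olate | COC#CCO[Li] | intermediate
10 | 3-methoxyprop-2-yn-1-ol | COC#CCO | intermediate
11 | tert-butyl[(3-methoxyprop-2-yn-1-yl)oxy]dimethylsilane | COC#CCO[Si](C)(C)C(C)(C)C | intermediate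
12 | benzyl 3-methyl-2-(oxomethylidene)but-3-enoate (vinylketene) | CC(=C)C(=C=O)C(=O)OCc1ccccc1 | intermediate
13 | benzyl 3-({[tert-butyl(dimethyl)silyl]oxy}methyl)-2-methoxy-4-oxo-1-(prop-1-en-2-yl)cyclobut-2-ene-1-carboxylate (racemic) | CC(=C)C1(C(=O)OCc2ccccc2)C(OC)=C(CO[Si](C)(C)C(C)(C)C)C1=O | intermediate
14 | benzyl (2Z)-4-({[tert-butyl(dimethyl)silyl]oxy}methyl)-3-methoxy-5-oxo-2-(prop-1-en-2-yl)penta-2,4-dienoate (dienylketene) | O=C=C(CO[Si](C)(C)C(C)(C)C)/C(OC)=C(\C(C)=C)C(=O)OCc1ccccc1 | intermediate
15 | benzyl 5-({[tert-butyl(dimethyl)silyl]oxy}methyl)-6-methoxy-2-methyl-4-oxocyclohexa-1,5-diene-1-carboxylate | CC1=C(C(=O)OCc2ccccc2)C(OC)=C(CO[Si](C)(C)C(C)(C)C)C(=O)C1 | intermediate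
16 | benzyl 3-({[tert-butyl(dimethyl)silyl]oxy}methyl)-4-hydroxy-2-methoxy-6-methylbenzoate | Cc1cc(O)c(CO[Si](C)(C)C(C)(C)C)c(OC)c1C(=O)OCc1ccccc1 | intermediate
17 | benzyl 3-({[tert-butyl(dimethyl)silyl]oxy}methyl)-2,4-dimethoxy-6-methylbenzoate | COc1cc(C)c(C(=O)OCc2ccccc2)c(OC)c1CO[Si](C)(C)C(C)(C)C | intermediate
18 | 3-({[tert-butyl(dimethyl)silyl]oxy}methyl)-2,4-dimethoxy-6-methylbenzoic acid | COc1cc(C)c(C(=O)O)c(OC)c1CO[Si](C)(C)C(C)(C)C | intermediate
19 | methyl 2,4-dihydroxy-3,6-dimethylbenzoate (methyl β-orsellinate) | COC(=O)c1c(C)cc(O)c(C)c1O | starting material
20 | 2,4-dihydroxy-3,6-dimethylbenzoic acid | OC(=O)c1c(C)cc(O)c(C)c1O | intermediate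
21 | benzyl 2,4-dihydroxy-3,6-dimethylbenzoate | Cc1cc(O)c(C)c(O)c1C(=O)OCc1ccccc1 | intermediate
22 | 3-({[tert-butyl(dimethyl)silyl]oxy}methyl)-2,4-dimethoxy-6-methylbenzoyl chloride | COc1cc(C)c(C(Cl)=O)c(OC)c1CO[Si](C)(C)C(C)(C)C | intermediate
23 | benzyl 4-{[3-({[tert-butyl(dimethyl)silyl]oxy}methyl)-2,4-dimethoxy-6-methylbenzoyl]oxy}-2-hydroxy-3,6-dimethylbenzoate | COc1cc(C)c(C(=O)Oc2cc(C)c(C(=O)OCc3ccccc3)c(O)c2C)c(OC)c1CO[Si](C)(C)C(C)(C)C | intermediate
24 | 4-{[3-({[tert-butyl(dimethyl)silyl]oxy}methyl)-2,4-dimethoxy-6-methylbenzoyl]oxy}-2-hydroxy-3,6-dimethylbenzoic acid | COc1cc(C)c(C(=O)Oc2cc(C)c(C(=O)O)c(O)c2C)c(OC)c1CO[Si](C)(C)C(C)(C)C | intermediate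
25 | 2-hydroxy-4-{[3-(hydroxymethyl)-2,4-dimethoxy-6-methylbenzoyl]oxy}-3,6-dimethylbenzoic acid | COc1cc(C)c(C(=O)Oc2cc(C)c(C(=O)O)c(O)c2C)c(OC)c1CO | target

## Step count and least certain steps

Total: 13 steps. Longest linear sequence: 9 steps (1, 2, 3, 6, 7, 8, 11, 12, 13).

**Step 6 (key step, proposed new method).** The likeliest failure is capture of ketene 12 by paths other than carbon–carbon (2+2) addition. These are closure of the first-formed adduct through the ester oxygen ((4+2) addition across the acylketene unit), dimerisation of the ketene, and direct acylation of the ynol ether by 5. The ring opening could also stall in the rotamer that turns the ester toward the ketene.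

The fallback uses known chemistry throughout; it sets out from ynol ether 11 and comes back at acid 18. The vinylketene is generated in the established way, by thermal opening of a cyclobutenone, and the carboxyl is introduced after the ring is made. Dichloroketene (from Cl3CCOCl and Zn) adds to propyne to give 4,4-dichloro-3-methylcyclobut-2-en-1-one F1, and zinc in acetic acid removes the chlorines to give 3-methylcyclobut-2-en-1-one F2. Heating F2 with 11 (Danheiser benzannulation in its original form) gives 2-({[tert-butyl(dimethyl)silyl]oxy}methyl)-3-methoxy-5-methylphenol F3. Methylation (MeI, K2CO3) gives the symmetrical diether tert-butyl[(2,6-dimethoxy-4-methylphenyl)methoxy]dimethylsilane F4, whose two free ring positions are equivalent. Bromination with NBS therefore gives the single bromide [(3-bromo-2,6-dimethoxy-4-methylphenyl)methoxy](tert-butyl)dimethylsilane F5. Bromine–lithium exchange (n-BuLi, −78 °C) and quenching with CO2 then deliver 18, so steps 1–3, 7 and 8 are not needed.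

**Step 4.** The likeliest failure is loss of the small hydroxy ynol ether during isolation, by evaporation or by acid-triggered hydration or Meyer–Schuster-type rearrangement. Incomplete double elimination of the chloroacetal is a second risk.

The fallback removes the free alcohol from the route instead of tuning its isolation. It sets out from 6 and comes back at 11: 8 is generated and trapped with 7 as before, and alkoxide 9 is silylated in the same flask with TBSCl (DMAP cat.), so that 10 is never liberated and the product is isolated as the non-volatile, base-stable silyl ether. No new compound is made.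

**Step 11.** The likeliest failure is slow acyl transfer from the di-ortho-substituted, electron-rich aroyl chloride to O-4', which leaves time for acylation at O-2' and for loss of the silyl group.

The fallback changes both the mechanism of ester formation and the oxidation level at C3; it sets out from 17 and comes back at 25. TBAF gives benzyl 3-(hydroxymethyl)-2,4-dimethoxy-6-methylbenzoate F6, and MnO2 oxidises it to benzyl 3-formyl-2,4-dimethoxy-6-methylbenzoate F7. Hydrogenolysis (H2, Pd/C, EtOAc) frees 3-formyl-2,4-dimethoxy-6-methylbenzoic acid F8, which has no acid-labile group. F8 is coupled with 21 by trifluoroacetic anhydride in toluene, the mixed-anhydride (aroylium) method that suits di-ortho-substituted depside acids, to give benzyl 4-[(3-formyl-2,4-dimethoxy-6-methylbenzoyl)oxy]-2-hydroxy-3,6-dimethylbenzoate F9. Hydrogenolysis gives 4-[(3-formyl-2,4-dimethoxy-6-methylbenzoyl)oxy]-2-hydroxy-3,6-dimethylbenzoic acid F10, and NaBH4 at 0 °C reduces only the aldehyde to give 25.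

**Step 12.** The likeliest failure is hydrogenolysis of the benzylic C3–O bond, directly or after loss of the silyl group. That over-reduction to the C3-methyl compound would be hard to separate; step 8 is the early test of the same risk.

The fallback takes hydrogen out of the end game; it sets out from 20 and comes back at 24. Alkylation of 20 with allyl bromide and KHCO3 in DMF gives prop-2-en-1-yl 2,4-dihydroxy-3,6-dimethylbenzoate F11. Acylation with 22 as in step 11 gives prop-2-en-1-yl 4-{[3-({[tert-butyl(dimethyl)silyl]oxy}methyl)-2,4-dimethoxy-6-methylbenzoyl]oxy}-2-hydroxy-3,6-dimethylbenzoate F12. Pd(PPh3)4 with morpholine in THF then removes the allyl group to give 24.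

## Further compounds

F1 | step 6 | 4,4-dichloro-3-methylcyclobut-2-en-1-one | CC1=CC(=O)C1(Cl)Cl
F2 | step 6 | 3-methylcyclobut-2-en-1-one | CC1=CC(=O)C1
F3 | step 6 | 2-({[tert-butyl(dimethyl)silyl]oxy}methyl)-3-methoxy-5-methylphenol | COc1cc(C)cc(O)c1CO[Si](C)(C)C(C)(C)C
F4 | step 6 | tert-butyl[(2,6-dimethoxy-4-methylphenyl)methoxy]dimethylsilane | COc1cc(C)cc(OC)c1CO[Si](C)(C)C(C)(C)C
F5 | step 6 | [(3-bromo-2,6-dimethoxy-4-methylphenyl)methoxy](tert-butyl)dimethylsilane | COc1cc(C)c(Br)c(OC)c1CO[Si](C)(C)C(C)(C)C
F0 | step 4 | none | none
F6 | step 11 | benzyl 3-(hydroxymethyl)-2,4-dimethoxy-6-methylbenzoate | COc1cc(C)c(C(=O)OCc2ccccc2)c(OC)c1CO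
F7 | step 11 | benzyl 3-formyl-2,4-dimethoxy-6-methylbenzoate | COc1cc(C)c(C(=O)OCc2ccccc2)c(OC)c1C=O
F8 | step 11 | 3-formyl-2,4-dimethoxy-6-methylbenzoic acid | COc1cc(C)c(C(=O)O)c(OC)c1C=O
F9 | step 11 | benzyl 4-[(3-formyl-2,4-dimethoxy-6-methylbenzoyl)oxy]-2-hydroxy-3,6-dimethylbenzoate | COc1cc(C)c(C(=O)Oc2cc(C)c(C(=O)OCc3ccccc3)c(O)c2C)c(OC)c1C=O
F10 | step 11 | 4-[(3-formyl-2,4-dimethoxy-6-methylbenzoyl)oxy]-2-hydroxy-3,6-dimethylbenzoic acid | COc1cc(C)c(C(=O)Oc2cc(C)c(C(=O)O)c(O)c2C)c(OC)c1C=O
F11 | step 12 | prop-2-en-1-yl 2,4-dihydroxy-3,6-dimethylbenzoate | C=CCOC(=O)c1c(C)cc(O)c(C)c1O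
F12 | step 12 | prop-2-en-1-yl 4-{[3-({[tert-butyl(dimethyl)silyl]oxy}methyl)-2,4-dimethoxy-6-methylbenzoyl]oxy}-2-hydroxy-3,6-dimethylbenzoate | COc1cc(C)c(C(=O)Oc2cc(C)c(C(=O)OCC=C)c(O)c2C)c(OC)c1CO[Si](C)(C)C(C)(C)C
A1 | alternative 1 | methyl 2-methoxy-6-methyl-4-{[(trifluoromethyl)sulfonyl]oxy}-3-(trimethylsilyl)benzoate | COC(=O)c1c(C)cc(OS(=O)(=O)C(F)(F)F)c([Si](C)(C)C)c1OC
A2 | alternative 1 | methyl 3,4-didehydro-2-methoxy-6-methylbenzoate (aryne) | COC1=C(C(=O)OC)C(C)=CC#C1
A3 | alternative 1 | N,N-dimethylformamide | CN(C)C=O
A4 | alternative 1 | methyl 3-formyl-4-hydroxy-2-methoxy-6-methylbenzoate | COC(=O)c1c(C)cc(O)c(C=O)c1OC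
A5 | alternative 2 | 3-({[tert-butyl(dimethyl)silyl]oxy}methyl)-4-methoxy-6-methyl-2H-pyran-2-one | COc1cc(C)oc(=O)c1CO[Si](C)(C)C(C)(C)C
A6 | alternative 2 | benzyl 3-methoxyprop-2-ynoate | COC#CC(=O)OCc1ccccc1
A7 | alternative 2 | benzyl 3-({[tert-butyl(dimethyl)silyl]oxy}methyl)-2,4-dimethoxy-6-methylbenzoate | COc1cc(C)c(C(=O)OCc2ccccc2)c(OC)c1CO[Si](C)(C)C(C)(C)C
A8 | alternative 3 | benzyl 4-methyl-3,5,7-trioxooctanoate | CC(=O)CC(=O)C(C)C(=O)CC(=O)OCc1ccccc1
A9 | alternative 3 | benzyl 2,4-dihydroxy-3,6-dimethylbenzoate | Cc1cc(O)c(C)c(O)c1C(=O)OCc1ccccc1
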